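**Strategy.** In ring C the carbonyl carbon C4 stands alone between C4a of ring A and C3. The pyranone can therefore be cut into three parts: an ortho-iodophenol (O1, C8a, C4a), carbon monoxide (C4) and an arylacetylene (C3, C2, ring B). A single palladium-catalysed carbonylative annulation in diethylamine forms C4a–C4, C4–C3 and O1–C2 and closes ring C. Its precursor is a pentasubstituted iodophenol that already holds the 8-methoxy group and benzyl ethers on the future O5 and O7, with only the future O1 free. The alkyne carries O4' as a triisopropylsilyl ether. The 3-methoxy group, the 7-prenyl ether and the two free phenols are set afterwards.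

Key step: step 9

**Remarks on the chemistry**
- The target has no stereocentre and no stereogenic double bond, so no stereochemical control is needed.
- 3,5-Bis(benzyloxy)-2-methoxyphenol has two free ring carbons: one ortho and one para to the hydroxyl. The iodination site is therefore a real selectivity question. Iodination is run last, on the free phenol, in a non-polar solvent, where steric shielding of the para carbon decides the outcome.
- The alkyne is made under cold, aprotic conditions, because carbonate in methanol could strip a silyl ether that sits para to a formyl group.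
- O5 and O7 are benzylated so that both fall together under neutral hydrogenolysis before the prenyl group arrives. O4' is silylated so that the last deprotection uses fluoride, which a prenyl ether tolerates.

**Step 1**
Reactants: 1 2,4,6-trihydroxybenzaldehyde
Product: 2 2,4-bis(benzyloxy)-6-hydroxybenzaldehyde
Conditions: BnBr (2.05 equiv), K2CO3, DMF, 0 °C → rt
Reagents that add atoms: benzyl bromide, BrCc1ccccc1
Why: Williamson etherification, in which the 4-OH and one ortho-OH are alkylated, after which the last hydroxyl is locked in a strong hydrogen bond to the formyl oxygen and is too poor a nucleophile under carbonate conditions to consume the limiting bromide.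

**Step 2**
Reactants: 2 2,4-bis(benzyloxy)-6-hydroxybenzaldehyde
Product: 3 2,4-bis(benzyloxy)-6-(methoxymethoxy)benzaldehyde
Conditions: NaH, MOMCl, DMF, 0 °C → rt
Reagents that add atoms: chloromethyl methyl ether, COCCl
Why: Irreversible deprotonation breaks the chelate and the phenoxide is alkylated (acetal protection); an acetal is chosen because, unlike an acyl or silyl group, it cannot migrate to the neighbouring phenoxide created in step 3 and it withstands peracid and carbonate.

**Step 3**
Reactants: 3 2,4-bis(benzyloxy)-6-(methoxymethoxy)benzaldehyde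
Product: 5 2,4-bis(benzyloxy)-6-(methoxymethoxy)phenol, via aryl formate 4 (not isolated)
Conditions: mCPBA (1.1 equiv), CH2Cl2, 0 °C → rt; reductive wash; then Et3N (cat.), MeOH, rt, argon
Reagents that add atoms: 3-chloroperoxybenzoic acid, OOC(=O)c1cccc(Cl)c1
Why: Baeyer–Villiger (Dakin-type) oxidation, in which the trialkoxyaryl group migrates far faster than hydrogen in the Criegee adduct to give formate 4, which amine-catalysed methanolysis cleaves without exposing the oxidation-prone phenol to strong base.

**Step 4**
Reactants: 5 2,4-bis(benzyloxy)-6-(methoxymethoxy)phenol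
Product: 6 1,5-bis(benzyloxy)-2-methoxy-3-(methoxymethoxy)benzene
Conditions: MeI, K2CO3, acetone, reflux
Reagents that add atoms: iodomethane, CI
Why: Williamson methylation of the only free hydroxyl installs the future 8-methoxy group, and the benzyl ethers and the acetal are inert to carbonate.

**Step 5**
Reactants: 6 1,5-bis(benzyloxy)-2-methoxy-3-(methoxymethoxy)benzene
Product: 7 3,5-bis(benzyloxy)-2-methoxyphenol
Conditions: conc. HCl (cat.), MeOH–THF, 45 °C
Reagents that add atoms: none
Why: Acid-catalysed acetal exchange with methanol carries the protecting group away as dimethoxymethane, which keeps formaldehyde equivalents off the electron-rich ring, while benzyl and methyl ethers are stable to dilute acid.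

**Step 6**
Reactants: 7 3,5-bis(benzyloxy)-2-methoxyphenol
Product: 8 3,5-bis(benzyloxy)-2-iodo-6-methoxyphenol
Conditions: NIS (1.0 equiv), CH2Cl2, −20 °C → 0 °C, dark
Reagents that add atoms: N-iodosuccinimide, O=C1CCC(=O)N1I
Why: Electrophilic aromatic iodination, in which the two free carbons are electronically alike but the para carbon lies between two benzyloxy groups (one pushed towards it by the adjacent methoxy group) while the ortho carbon is flanked by the small hydroxyl that can hydrogen-bond to the imide, so iodine should enter ortho as it does in 3,5-dialkoxyphenols, and one equivalent at low temperature limits di-iodination.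

**Step 7**
Reactants: 9 vanillin
Product: 10 3-methoxy-4-(triisopropylsilyloxy)benzaldehyde
Conditions: TIPSCl, imidazole, DMF, rt
Reagents that add atoms: chlorotriisopropylsilane, CC(C)[Si](Cl)(C(C)C)C(C)C
Why: Imidazole-promoted silylation of the phenol gives the aryl silyl ether most resistant to amines, amide bases and carbonate, one that hydrogenolysis leaves alone and fluoride removes.

**Step 8**
Reactants: 10 3-methoxy-4-(triisopropylsilyloxy)benzaldehyde
Product: 11 (4-ethynyl-2-methoxyphenoxy)triisopropylsilane
Conditions: Me3SiCHN2, LiN(iPr)2, THF, −78 °C; then 10, −78 °C → rt; H2O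
Reagents that add atoms: (trimethylsilyl)diazomethane, C[Si](C)(C)C=[N+]=[N-]
Why: Colvin variant of the Seyferth–Gilbert homologation, in which the lithiated diazomethane adds to the aldehyde, Peterson-type loss of silanolate and then of N2 gives an alkylidene carbene, and its 1,2-hydride shift yields the terminal alkyne in a medium that cannot desilylate the phenol.

**Step 9**
Reactants: 8 3,5-bis(benzyloxy)-2-iodo-6-methoxyphenol; 11 (4-ethynyl-2-methoxyphenoxy)triisopropylsilane (1.4 equiv); 12 carbon monoxide
Product: 15 5,7-bis(benzyloxy)-8-methoxy-2-[3-methoxy-4-(triisopropylsilyloxy)phenyl]-4H-chromen-4-one, via ortho-hydroxyaryl ynone 13 (not isolated), via diethylamino enone 14 (not isolated)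
Conditions: PdCl2(dppf) (5 mol %), CO (10 bar), Et2NH, 90 °C, autoclave
Reagents that add atoms: carbon monoxide 12, [C-]#[O+]; diethylamine, CCNCC (present only in intermediate 14, released again on ring closure)
Why: Oxidative addition of the C4a–I bond of 8 to zerovalent palladium (formed in situ from PdCl2(dppf)) is followed by migratory insertion of CO, the resulting aroylpalladium iodide takes up the acetylide of 11 with the help of the amine, and reductive elimination releases ynone 13, which sets C4a–C4 and C4–C3. Conjugate addition of diethylamine converts 13 into enaminone 14, whose amino group is then displaced at C2 by the C8a hydroxyl through addition–elimination, so ring C closes in the 6-endo-trig mode with formation of O1–C2. The closest known reaction type is the palladium-catalysed carbonylative annulation of ortho-iodophenols with terminal arylacetylenes, a copper-free carbonylative Sonogashira coupling followed by cyclisation, applied here to a more crowded and electron-rich iodide than usual. No stereocentre is formed. The step needs carbonylative rather than direct alkynylation, which CO pressure, the absence of copper and the fast CO insertion of an electron-rich, doubly ortho-substituted arylpalladium species favour, and it needs 6-endo closure to the flavone rather than 5-exo closure to the aurone, which the secondary amine secures by making C2 the only electrophilic carbon before the phenol attacks. Constitutional selectivity is built into 8, because O5 and O7 are benzylated and only the hydroxyl next to the methoxy-bearing carbon can close the ring, so the 8-methoxy and not the 6-methoxy flavone must result.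

**Step 10**
Reactants: 15 5,7-bis(benzyloxy)-8-methoxy-2-[3-methoxy-4-(triisopropylsilyloxy)phenyl]-4H-chromen-4-one
Product: 18 5,7-bis(benzyloxy)-3-hydroxy-8-methoxy-2-[3-methoxy-4-(triisopropylsilyloxy)phenyl]-4H-chromen-4-one, via 3-lithioflavone 16 (not isolated), via dimethyl flavon-3-ylboronate 17 (not isolated)
Conditions: LiN(iPr)2 (1.5 equiv), THF, −78 °C, 15 min; B(OMe)3 (3 equiv), −78 °C → 0 °C; AcOH, 30% H2O2, 0 °C → rt
Reagents that add atoms: hydrogen peroxide, OO; trimethyl borate, COB(OC)OC (boron only in intermediate 17); LiN(iPr)2, [Li]N(C(C)C)C(C)C (lithium only in intermediate 16)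
Why: Deprotonation of the flavone at C3 (the vinylic C–H beside the carbonyl is the most acidic site for the hindered amide base at −78 °C), electrophilic borylation and oxidative boron-to-oxygen 1,2-migration form a known passage from flavones to flavonols, and benzyl, methyl and silyl ethers are inert to it.

**Step 11**
Reactants: 18 5,7-bis(benzyloxy)-3-hydroxy-8-methoxy-2-[3-methoxy-4-(triisopropylsilyloxy)phenyl]-4H-chromen-4-one
Product: 19 5,7-bis(benzyloxy)-3,8-dimethoxy-2-[3-methoxy-4-(triisopropylsilyloxy)phenyl]-4H-chromen-4-one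
Conditions: MeI, K2CO3, dry acetone, 40 °C
Reagents that add atoms: iodomethane, CI
Why: Williamson methylation of the acidic enolic 3-OH, the only free hydroxyl, under anhydrous carbonate conditions that a triisopropylsilyl aryl ether tolerates.

**Step 12**
Reactants: 19 5,7-bis(benzyloxy)-3,8-dimethoxy-2-[3-methoxy-4-(triisopropylsilyloxy)phenyl]-4H-chromen-4-one
Product: 20 5,7-dihydroxy-3,8-dimethoxy-2-[3-methoxy-4-(triisopropylsilyloxy)phenyl]-4H-chromen-4-one
Conditions: H2 (1 atm), 10% Pd/C, EtOAc–THF, rt
Reagents that add atoms: none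
Why: Catalytic hydrogenolysis cleaves both benzylic C–O bonds under neutral conditions, while the tetrasubstituted conjugated C2–C3 bond, the silyl ether and the methyl ethers are unaffected.

**Step 13**
Reactants: 20 5,7-dihydroxy-3,8-dimethoxy-2-[3-methoxy-4-(triisopropylsilyloxy)phenyl]-4H-chromen-4-one
Product: 21 5-hydroxy-3,8-dimethoxy-7-(3-methylbut-2-enyloxy)-2-[3-methoxy-4-(triisopropylsilyloxy)phenyl]-4H-chromen-4-one
Conditions: prenyl bromide (1.1 equiv), K2CO3 (1.2 equiv), dry acetone, rt → 40 °C
Reagents that add atoms: prenyl bromide (1-bromo-3-methylbut-2-ene), CC(C)=CCBr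
Why: Chemoselective Williamson etherification, since the 7-OH is a vinylogous acid of C4=O and the most acidic hydroxyl whereas the 5-OH is held in a hydrogen bond to C4=O, so about one equivalent of base and bromide should give SN2 alkylation at O7 only.

**Step 14**
Reactants: 21 5-hydroxy-3,8-dimethoxy-7-(3-methylbut-2-enyloxy)-2-[3-methoxy-4-(triisopropylsilyloxy)phenyl]-4H-chromen-4-one
Product: 22 5,4'-dihydroxy-3,8,3'-trimethoxy-7-prenyloxyflavone
Conditions: Bu4NF, AcOH (1:1), THF, 0 °C
Reagents that add atoms: none
Why: Fluoride-induced desilylation driven by the strong Si–F bond, with acetic acid buffering the phenoxide, leaves untouched the prenyl ether that neither acid nor hydrogenation would spare.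

**Compound list**
1 | 2,4,6-trihydroxybenzaldehyde | O=Cc1c(O)cc(O)cc1O | starting material
2 | 2,4-bis(benzyloxy)-6-hydroxybenzaldehyde | O=Cc1c(O)cc(OCc2ccccc2)cc1OCc1ccccc1 | intermediate
3 | 2,4-bis(benzyloxy)-6-(methoxymethoxy)benzaldehyde | O=Cc1c(OCOC)cc(OCc2ccccc2)cc1OCc1ccccc1 | intermediate
4 | 2,4-bis(benzyloxy)-6-(methoxymethoxy)phenyl formate (not isolated) | O=COc1c(OCOC)cc(OCc2ccccc2)cc1OCc1ccccc1 | intermediate
5 | 2,4-bis(benzyloxy)-6-(methoxymethoxy)phenol | Oc1c(OCOC)cc(OCc2ccccc2)cc1OCc1ccccc1 | intermediate
6 | 1,5-bis(benzyloxy)-2-methoxy-3-(methoxymethoxy)benzene | COc1c(OCOC)cc(OCc2ccccc2)cc1OCc1ccccc1 | intermediate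
7 | 3,5-bis(benzyloxy)-2-methoxyphenol | COc1c(O)cc(OCc2ccccc2)cc1OCc1ccccc1 | intermediate
8 | 3,5-bis(benzyloxy)-2-iodo-6-methoxyphenol | COc1c(O)c(I)c(OCc2ccccc2)cc1OCc1ccccc1 | intermediate
9 | vanillin (4-hydroxy-3-methoxybenzaldehyde) | COc1cc(C=O)ccc1O | starting material
10 | 3-methoxy-4-(triisopropylsilyloxy)benzaldehyde | COc1cc(C=O)ccc1O[Si](C(C)C)(C(C)C)C(C)C | intermediate
11 | (4-ethynyl-2-methoxyphenoxy)triisopropylsilane | C#Cc1ccc(O[Si](C(C)C)(C(C)C)C(C)C)c(OC)c1 | intermediate
12 | carbon monoxide | [C-]#[O+] | starting material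
13 | 1-[4,6-bis(benzyloxy)-2-hydroxy-3-methoxyphenyl]-3-[3-methoxy-4-(triisopropylsilyloxy)phenyl]prop-2-yn-1-one (not isolated) | COc1c(O)c(C(=O)C#Cc2ccc(O[Si](C(C)C)(C(C)C)C(C)C)c(OC)c2)c(OCc2ccccc2)cc1OCc1ccccc1 | intermediate
14 | (E)-1-[4,6-bis(benzyloxy)-2-hydroxy-3-methoxyphenyl]-3-(diethylamino)-3-[3-methoxy-4-(triisopropylsilyloxy)phenyl]prop-2-en-1-one (not isolated; push–pull double bond, geometry labile) | CCN(CC)/C(=C/C(=O)c1c(O)c(OC)c(OCc2ccccc2)cc1OCc1ccccc1)c1ccc(O[Si](C(C)C)(C(C)C)C(C)C)c(OC)c1 | intermediate
15 | 5,7-bis(benzyloxy)-8-methoxy-2-[3-methoxy-4-(triisopropylsilyloxy)phenyl]-4H-chromen-4-one | COc1cc(-c2cc(=O)c3c(OCc4ccccc4)cc(OCc4ccccc4)c(OC)c3o2)ccc1O[Si](C(C)C)(C(C)C)C(C)C | intermediate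
16 | 3-lithio derivative of 15 (not isolated) | COc1cc(-c2oc3c(OC)c(OCc4ccccc4)cc(OCc4ccccc4)c3c(=O)c2[Li])ccc1O[Si](C(C)C)(C(C)C)C(C)C | intermediate
17 | dimethyl boronate at C3 of 15 (not isolated) | COc1cc(-c2oc3c(OC)c(OCc4ccccc4)cc(OCc4ccccc4)c3c(=O)c2B(OC)OC)ccc1O[Si](C(C)C)(C(C)C)C(C)C | intermediate
18 | 5,7-bis(benzyloxy)-3-hydroxy-8-methoxy-2-[3-methoxy-4-(triisopropylsilyloxy)phenyl]-4H-chromen-4-one | COc1cc(-c2oc3c(OC)c(OCc4ccccc4)cc(OCc4ccccc4)c3c(=O)c2O)ccc1O[Si](C(C)C)(C(C)C)C(C)C | intermediate
19 | 5,7-bis(benzyloxy)-3,8-dimethoxy-2-[3-methoxy-4-(triisopropylsilyloxy)phenyl]-4H-chromen-4-one | COc1cc(-c2oc3c(OC)c(OCc4ccccc4)cc(OCc4ccccc4)c3c(=O)c2OC)ccc1O[Si](C(C)C)(C(C)C)C(C)C | intermediate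
20 | 5,7-dihydroxy-3,8-dimethoxy-2-[3-methoxy-4-(triisopropylsilyloxy)phenyl]-4H-chromen-4-one | COc1cc(-c2oc3c(OC)c(O)cc(O)c3c(=O)c2OC)ccc1O[Si](C(C)C)(C(C)C)C(C)C | intermediate
21 | 5-hydroxy-3,8-dimethoxy-7-(3-methylbut-2-enyloxy)-2-[3-methoxy-4-(triisopropylsilyloxy)phenyl]-4H-chromen-4-one | COc1cc(-c2oc3c(OC)c(OCC=C(C)C)cc(O)c3c(=O)c2OC)ccc1O[Si](C(C)C)(C(C)C)C(C)C | intermediate
22 | 5,4'-dihydroxy-3,8,3'-trimethoxy-7-prenyloxyflavone | COc1cc(-c2oc3c(OC)c(OCC=C(C)C)cc(O)c3c(=O)c2OC)ccc1O | target

**Step count.** Total: 14 steps. Longest linear sequence: 12 steps (steps 1–6 and 9–14).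

**Steps most likely to fail**

First, step 9.
- What may go wrong: insertion of zerovalent palladium into the crowded, electron-rich C–I bond may be slow. Reductive loss of iodine, CO-free alkynylation with benzofuran closure, interception of the acyl complex by the amine, or erosion of the silyl ether at the required temperature could then take over.
- Fallback: it brings C4 in as a formyl carbon and uses neither palladium nor CO. It sets out from 7 and 11 and comes back at 15.
- Phenol 7 is formylated with MgCl2, Et3N and paraformaldehyde in MeCN at reflux (Casnati–Skattebøl formylation). This phenoxide-directed process reaches only the ortho carbon and gives 4,6-bis(benzyloxy)-2-hydroxy-3-methoxybenzaldehyde F1.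
- Alkyne 11 is deprotonated with n-BuLi (THF, −78 °C) to lithium [3-methoxy-4-(triisopropylsilyloxy)phenyl]acetylide F2.
- A little over two equivalents of F2 add to F1 to give racemic 1-[4,6-bis(benzyloxy)-2-hydroxy-3-methoxyphenyl]-3-[3-methoxy-4-(triisopropylsilyloxy)phenyl]prop-2-yn-1-ol F3.
- MnO2 in CH2Cl2 oxidises F3 to ynone 13. Warming 13 in Et2NH–EtOH leads through 14 to 15.

Second, step 10.
- What may go wrong: the lithiated flavone may add to unreacted flavone at C2, the anion may ring-open on warming, or capture by the borate may be incomplete.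
- Fallback: it transfers electrophilic oxygen to the C2–C3 double bond instead of metalating the C–H bond. It sets out from 15 and comes back at 18.
- Dimethyldioxirane in acetone–CH2Cl2 at 0 °C should epoxidise the enol-ether-like double bond to the racemic cis-fused 2,3-epoxide of flavone 15 F4.
- Catalytic p-TsOH opens F4 at C2 through the oxocarbenium ion, and loss of H3 then gives flavonol 18.

Third, step 6.
- What may go wrong: the iodinating agent may attack the para carbon or both free carbons, or it may oxidise the electron-rich phenol.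
- Fallback: it replaces electrophilic substitution by directed ortho-metalation. It sets out from 6 and comes back at 8.
- n-BuLi in THF at −20 to 0 °C is guided by chelation to the acetal oxygens to the C–H between the methoxymethoxy and benzyloxy groups. This gives [4,6-bis(benzyloxy)-3-methoxy-2-(methoxymethoxy)phenyl]lithium F5.
- Iodine converts F5 into 1,5-bis(benzyloxy)-2-iodo-4-methoxy-3-(methoxymethoxy)benzene F6.
- p-TsOH in MeOH at rt to 40 °C removes the acetal to give 8.

**Further compounds**
F1 | step 9 | 4,6-bis(benzyloxy)-2-hydroxy-3-methoxybenzaldehyde | COc1c(O)c(C=O)c(OCc2ccccc2)cc1OCc1ccccc1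
F2 | step 9 | lithium [3-methoxy-4-(triisopropylsilyloxy)phenyl]acetylide | [Li]C#Cc1ccc(O[Si](C(C)C)(C(C)C)C(C)C)c(OC)c1
F3 | step 9 | racemic 1-[4,6-bis(benzyloxy)-2-hydroxy-3-methoxyphenyl]-3-[3-methoxy-4-(triisopropylsilyloxy)phenyl]prop-2-yn-1-ol | COc1c(O)c(C(O)C#Cc2ccc(O[Si](C(C)C)(C(C)C)C(C)C)c(OC)c2)c(OCc2ccccc2)cc1OCc1ccccc1
F4 | step 10 | racemic cis-fused 2,3-epoxide of flavone 15 (one enantiomer drawn) | O=C1c2c(OCc3ccccc3)cc(OCc3ccccc3)c(OC)c2O[C@]2(c3ccc(O[Si](C(C)C)(C(C)C)C(C)C)c(OC)c3)O[C@H]12
F5 | step 6 | [4,6-bis(benzyloxy)-3-methoxy-2-(methoxymethoxy)phenyl]lithium | [Li]c1c(OCOC)c(OC)c(OCc2ccccc2)cc1OCc1ccccc1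
F6 | step 6 | 1,5-bis(benzyloxy)-2-iodo-4-methoxy-3-(methoxymethoxy)benzene | COCOc1c(I)c(OCc2ccccc2)cc(OCc2ccccc2)c1OC
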